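## Retrosynthetic overview

1. Locants (germacrane style): ten-membered ring C1–C10 with Z-C1=C10(Me) and Z-C4(Me)=C5; lactone C12(=O)–O–C6 fused at C6–C7; C11=C13H2; C8 carries the ester oxygen; C9 is the ketone.
2. Last bond: the C8–O acyl bond, from the C8 alcohol and (2S,3S)-2,3-dimethyloxirane-2-carboxylic acid, whose oxirane is made first by Sharpless epoxidation.
3. Key disconnection C7–C8: the ten-membered carbocycle is closed last, by ring contraction of a transient 13-membered oxonium ylide (copper carbene at C8 of a C9 diazoketone plus the ether oxygen on C13, then [2,3]-shift of C8 onto C7 with loss of the O–C13 bond).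
4. Enabling feature: the array O–C8–C7–C11=C13 next to the C9 carbonyl, a homoallylic oxygen whose allyl part is the α-methylene lactone. Read backwards it is a 3-(alkoxymethyl)butenolide (C7=C11, C13–OR), an allyl ether that is also a Michael acceptor at C7, with C8 made nucleophilic by the C9 acyl group.
5. Ring order: oxirane (acid side chain) → butenolide (C6 by asymmetric alkynylation of a neryl-acetate-derived Z-enal; Z-C1=C10 by Still–Gennari olefination; Red-Al/I2 then Pd/CO) → ten-membered ring (key step).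

Key step: step 17

Assumption: in step 10 the alkynyl group must add to the Re face of aldehyde 12; (R,R)-ProPhenol is written for this, and the equally available (S,S)-ligand would be used without other change if the sense of induction proves opposite.

## Route

Step 1
Reactants: 1 methyl (2Z)-2-methylbut-2-enoate (methyl angelate)
Product: 2 (2Z)-2-methylbut-2-en-1-ol
Conditions: DIBAL-H (2.2 equiv), CH2Cl2, −78 °C; Rochelle salt work-up
Reagents that add atoms: none
Why: 1,2-Reduction of the unsaturated ester with DIBAL-H should give the allylic alcohol without touching the Z double bond.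

Step 2
Reactants: 2 (2Z)-2-methylbut-2-en-1-ol
Product: 3 [(2R,3S)-2,3-dimethyloxiran-2-yl]methanol
Conditions: Ti(OiPr)4 (10 mol %), D-(−)-diisopropyl tartrate (12 mol %), t-BuOOH (anhydrous), 4 Å MS, CH2Cl2, −20 °C
Reagents that add atoms: tert-butyl hydroperoxide CC(C)(C)OO
Why: Sharpless asymmetric epoxidation, in which the D-(−)-tartrate complex should select the alkene face that gives the (2R,3S)-epoxy alcohol, while syn oxygen transfer keeps CH2OH and the C3 methyl cis as in the Z-alkene.

Step 3
Reactants: 3 [(2R,3S)-2,3-dimethyloxiran-2-yl]methanol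
Product: 4 (2S,3S)-2,3-dimethyloxirane-2-carboxylic acid
Conditions: RuCl3·xH2O (2 mol %), NaIO4 (4 equiv), MeCN/EtOAc/H2O, 0 °C to rt
Reagents that add atoms: sodium periodate [Na+].[O-]I(=O)(=O)=O; water O
Why: RuO4-catalysed oxidation of the primary alcohol to the acid should leave both oxirane centres untouched (the C2 descriptor changes from R to S only through the CIP ranking).

Step 4
Reactants: 5 prop-2-yn-1-ol
Product: 6 1-methoxy-4-[(prop-2-yn-1-yloxy)methyl]benzene
Conditions: NaH, 4-methoxybenzyl chloride, Bu4NI (cat.), THF, 0 °C to rt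
Reagents that add atoms: 4-methoxybenzyl chloride COc1ccc(CCl)cc1
Why: Williamson etherification of the primary alkoxide with the benzylic chloride.

Step 5
Reactants: 7 (2Z)-3,7-dimethylocta-2,6-dien-1-yl acetate (neryl acetate)
Product: 8 (2Z)-5-(3,3-dimethyloxiran-2-yl)-3-methylpent-2-en-1-yl acetate
Conditions: mCPBA (1.05 equiv), NaHCO3, CH2Cl2, 0 °C
Reagents that add atoms: 3-chloroperbenzoic acid OOC(=O)c1cccc(Cl)c1
Why: Prilezhaev epoxidation should be chemoselective for the distal, more electron-rich trisubstituted alkene, because the allylic acetate deactivates the 2,3-alkene; the new centre is racemic and is destroyed in step 6.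

Step 6
Reactants: 8 (2Z)-5-(3,3-dimethyloxiran-2-yl)-3-methylpent-2-en-1-yl acetate
Product: 9 (2Z)-3-methyl-6-oxohex-2-en-1-yl acetate
Conditions: H5IO6 (1.1 equiv), THF/H2O, 0 °C
Reagents that add atoms: none
Why: Epoxide hydrolysis and Malaprade glycol cleavage in one pot should give the aldehyde and acetone while the Z-alkene and the acetate survive.

Step 7
Reactants: 9 (2Z)-3-methyl-6-oxohex-2-en-1-yl acetate
Product: 10 ethyl (2Z,6Z)-8-acetoxy-2,6-dimethylocta-2,6-dienoate
Conditions: ethyl 2-[bis(2,2,2-trifluoroethoxy)phosphoryl]propanoate, KHMDS, 18-crown-6, THF, −78 °C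
Reagents that add atoms: ethyl 2-[bis(2,2,2-trifluoroethoxy)phosphoryl]propanoate CCOC(=O)C(C)P(=O)(OCC(F)(F)F)OCC(F)(F)F
Why: Still–Gennari olefination, in which the electron-poor phosphonate with a dissociated potassium counter-ion should give the kinetic Z-trisubstituted enoate (the later C1=C10).

Step 8
Reactants: 10 ethyl (2Z,6Z)-8-acetoxy-2,6-dimethylocta-2,6-dienoate
Product: 11 ethyl (2Z,6Z)-8-hydroxy-2,6-dimethylocta-2,6-dienoate
Conditions: K2CO3 (0.2 equiv), EtOH, 0 °C to rt
Reagents that add atoms: none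
Why: Base-catalysed ethanolysis should remove the acetate only, since exchange at the conjugated ethyl ester is degenerate in ethanol.

Step 9
Reactants: 11 ethyl (2Z,6Z)-8-hydroxy-2,6-dimethylocta-2,6-dienoate
Product: 12 ethyl (2Z,6Z)-2,6-dimethyl-8-oxoocta-2,6-dienoate
Conditions: Dess–Martin periodinane, NaHCO3, CH2Cl2, 0 °C; used at once
Reagents that add atoms: none
Why: Buffered Dess–Martin oxidation of the allylic alcohol should give the Z-enal without Z to E isomerisation.

Step 10
Reactants: 12 ethyl (2Z,6Z)-2,6-dimethyl-8-oxoocta-2,6-dienoate; 6 1-methoxy-4-[(prop-2-yn-1-yloxy)methyl]benzene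
Product: 14 ethyl (2Z,6Z,8S)-8-hydroxy-11-[(4-methoxyphenyl)methoxy]-2,6-dimethylundeca-2,6-dien-9-ynoate, via alkynyl(methyl)zinc 13 (not isolated)
Conditions: 6 (2.8 equiv), Me2Zn (2.9 equiv), (R,R)-ProPhenol (20 mol %), Ph3P=O (40 mol %), toluene, 0 °C; then 12, 0–4 °C
Reagents that add atoms: none
Why: Dinuclear zinc–ProPhenol asymmetric alkynylation of an α,β-unsaturated aldehyde, in which the chiral dizinc pocket should deliver the alkynyl group to the Re face and so set the (S)-carbinol that becomes C6.

Step 11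
Reactants: 14 ethyl (2Z,6Z,8S)-8-hydroxy-11-[(4-methoxyphenyl)methoxy]-2,6-dimethylundeca-2,6-dien-9-ynoate
Product: 15 (2Z,6Z,8S)-11-[(4-methoxyphenyl)methoxy]-2,6-dimethylundeca-2,6-dien-9-yne-1,8-diol
Conditions: DIBAL-H (3.5 equiv), CH2Cl2, −78 °C
Reagents that add atoms: none
Why: DIBAL-H 1,2-reduction of the enoate removes the only group that would not survive the hydroalumination of step 12.

Step 12
Reactants: 15 (2Z,6Z,8S)-11-[(4-methoxyphenyl)methoxy]-2,6-dimethylundeca-2,6-dien-9-yne-1,8-diol
Product: 17 (2Z,6Z,8S,9Z)-10-iodo-11-[(4-methoxyphenyl)methoxy]-2,6-dimethylundeca-2,6,9-triene-1,8-diol, via cyclic alkenylalanate 16 (not isolated)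
Conditions: Red-Al (3.5 equiv), THF, 0 °C to rt; then I2, THF, −78 °C
Reagents that add atoms: iodine II
Why: Alkoxide-directed trans-hydroalumination of the propargylic alcohol places aluminium on the distal alkyne carbon, and iodinolysis with retention should give the (Z)-γ-iodo allylic alcohol; the low temperature is meant to suppress β-elimination of the p-methoxybenzyloxy group.

Step 13
Reactants: 17 (2Z,6Z,8S,9Z)-10-iodo-11-[(4-methoxyphenyl)methoxy]-2,6-dimethylundeca-2,6,9-triene-1,8-diol
Product: 18 (5S)-5-[(1Z,5Z)-7-hydroxy-2,6-dimethylhepta-1,5-dien-1-yl]-3-{[(4-methoxyphenyl)methoxy]methyl}furan-2(5H)-one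
Conditions: PdCl2(PPh3)2 (5 mol %), CO (1 atm), K2CO3 (2 equiv), THF, rt
Reagents that add atoms: carbon monoxide [C-]#[O+]
Why: Palladium-catalysed carbonylative lactonisation (oxidative addition, CO insertion, capture of the acylpalladium by the cis γ-hydroxyl) should close the butenolide, and the weak heterogeneous base is chosen to spare the C6 centre.

Step 14
Reactants: 18 (5S)-5-[(1Z,5Z)-7-hydroxy-2,6-dimethylhepta-1,5-dien-1-yl]-3-{[(4-methoxyphenyl)methoxy]methyl}furan-2(5H)-one
Product: 19 (2Z,6Z)-7-[(2S)-4-{[(4-methoxyphenyl)methoxy]methyl}-5-oxo-2,5-dihydrofuran-2-yl]-2,6-dimethylhepta-2,6-dienal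
Conditions: Dess–Martin periodinane, NaHCO3, CH2Cl2, 0 °C
Reagents that add atoms: none
Why: Buffered Dess–Martin oxidation of the primary allylic alcohol should give the Z-enal under non-basic conditions that leave the butenolide centre alone.

Step 15
Reactants: 19 (2Z,6Z)-7-[(2S)-4-{[(4-methoxyphenyl)methoxy]methyl}-5-oxo-2,5-dihydrofuran-2-yl]-2,6-dimethylhepta-2,6-dienal
Product: 20 (2Z,6Z)-7-[(2S)-4-{[(4-methoxyphenyl)methoxy]methyl}-5-oxo-2,5-dihydrofuran-2-yl]-2,6-dimethylhepta-2,6-dienoic acid
Conditions: NaClO2, NaH2PO4, 2-methyl-2-butene, t-BuOH/H2O, 0 °C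
Reagents that add atoms: sodium chlorite [Na+].[O-]Cl=O
Why: Pinnick oxidation should convert the enal into the acid with retention of the Z geometry, with the alkene scavenger protecting the other double bonds from hypochlorite.

Step 16
Reactants: 20 (2Z,6Z)-7-[(2S)-4-{[(4-methoxyphenyl)methoxy]methyl}-5-oxo-2,5-dihydrofuran-2-yl]-2,6-dimethylhepta-2,6-dienoic acid
Product: 22 (5S)-5-[(1Z,5Z)-8-diazo-2,6-dimethyl-7-oxoocta-1,5-dien-1-yl]-3-{[(4-methoxyphenyl)methoxy]methyl}furan-2(5H)-one, via acid chloride 21 (not isolated)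
Conditions: 1-chloro-N,N,2-trimethylprop-1-en-1-amine (1.2 equiv), CH2Cl2, 0 °C; then CH2N2 (3 equiv), Et2O, 0 °C
Reagents that add atoms: diazomethane C=[N+]=[N-]
Why: Acid chloride formation under neutral, HCl-free conditions followed by acylation of diazomethane (the first stage of an Arndt–Eistert sequence) should give the diazoketone without Z to E isomerisation; the short reaction at 0 °C is meant to outrun dipolar cycloaddition to the butenolide.

Step 17
Reactants: 22 (5S)-5-[(1Z,5Z)-8-diazo-2,6-dimethyl-7-oxoocta-1,5-dien-1-yl]-3-{[(4-methoxyphenyl)methoxy]methyl}furan-2(5H)-one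
Product: 24 (6S,7S,8R)-8-[(4-methoxyphenyl)methoxy]-9-oxogermacra-1(10)Z,4Z,11(13)-trien-12,6-olide, via cyclic oxonium ylide 23 (not isolated)
Conditions: Cu(hfacac)2 (10 mol %), CH2Cl2, reflux; 22 added by syringe pump over 10 h (final about 2 mM)
Reagents that add atoms: none
Why: Proposed new method: copper-catalysed loss of N2 from 22 should give an electrophilic copper carbene at C8, the C13 ether oxygen captures it and closes the 13-membered oxonium ylide 23 (ring closure by oxygen-to-carbene attack), and the enolate-like ylide carbon C8 then bonds to C7 of the butenolide C7=C11 bond through a five-membered envelope [2,3]-sigmatropic transition state while O–C13 breaks, which closes the ten-membered carbocycle as a 10-exo-trig ring contraction (13 to 10) and sets free the C11=C13 methylene, the C8–O ether and the C9 ketone in the same event. The closest known reaction types are the Cu- or Rh-catalysed oxonium ylide formation/[2,3]-rearrangement of diazoketones with allyl ethers, its macrocyclic form in which diazoacetates tethered to allyl ethers contract 13-membered ylides to ten-membered lactones, and the anionic [2,3]-Wittig ring contraction of 13-membered allylic ethers to germacrane rings; what is new is the acrylate-type allyl ether embedded in a butenolide and the carbocyclic product. The polarity is matched (nucleophilic ylide carbon, β-carbon of an unsaturated lactone) and the reverse reaction would be a 5-endo attack of the C8 oxygen on C13, so the rearrangement should be irreversible. C7 is controlled by C6: the eight-atom arm is anchored on the face of C6 that carries C5 and, with its two Z double bonds, is a compact double U that is expected to present C8 to the same face of C7, which gives the cis-fused lactone (7S). C8 is controlled by the forming ring: in the envelope the acyl carbon C9 must point away from the lactone (exo), because the endo placement would need two consecutive eclipsed torsions (C5–C6–C7–C8 and C6–C7–C8–C9) in the ten-membered ring, and exo bonding on the E-configured C13–C11=C7–C6 allyl ether gives 8R. The step needs ylide formation to win over cyclopropanation of C4=C5 and allylic C–H insertion, for which the hexafluoroacetylacetonate copper catalyst, the electron-poor C7=C11 bond and slow addition at high dilution are relied on.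

Step 18
Reactants: 24 (6S,7S,8R)-8-[(4-methoxyphenyl)methoxy]-9-oxogermacra-1(10)Z,4Z,11(13)-trien-12,6-olide
Product: 25 (6S,7R,8R)-8-hydroxy-9-oxogermacra-1(10)Z,4Z,11(13)-trien-12,6-olide
Conditions: DDQ (1.5 equiv), CH2Cl2/pH 7 phosphate buffer (10:1), 0 °C
Reagents that add atoms: none
Why: Oxidative cleavage of the p-methoxybenzyl ether by DDQ under buffered conditions should free the C8 hydroxyl without touching the dienone or the α-methylene lactone (the C7 descriptor changes from S to R only through the CIP ranking).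

Step 19
Reactants: 25 (6S,7R,8R)-8-hydroxy-9-oxogermacra-1(10)Z,4Z,11(13)-trien-12,6-olide; 4 (2S,3S)-2,3-dimethyloxirane-2-carboxylic acid
Product: 27 (6S,7S,8R)-8-{[(2S,3S)-2,3-dimethyloxiran-2-yl]carbonyloxy}-9-oxogermacra-1(10)Z,4Z,11(13)-trien-12,6-olide, via mixed anhydride 26 (not isolated)
Conditions: 4, 2,4,6-trichlorobenzoyl chloride, Et3N, toluene, rt; then 25, DMAP, toluene, 0 °C to rt
Reagents that add atoms: none
Why: Yamaguchi esterification acylates the hindered α-ketol oxygen through the mixed anhydride without breaking the C8–O bond, so the 8R configuration is retained; low temperature and a short contact time with DMAP are meant to avoid enolisation at C8.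

## Compound list

1 | methyl (2Z)-2-methylbut-2-enoate (methyl angelate) | C/C=C(/C)C(=O)OC | starting material
2 | (2Z)-2-methylbut-2-en-1-ol | C/C=C(/C)CO | intermediate
3 | [(2R,3S)-2,3-dimethyloxiran-2-yl]methanol | OC[C@@]1(C)O[C@H]1C | intermediate
4 | (2S,3S)-2,3-dimethyloxirane-2-carboxylic acid | OC(=O)[C@@]1(C)O[C@H]1C | intermediate
5 | prop-2-yn-1-ol | C#CCO | starting material
6 | 1-methoxy-4-[(prop-2-yn-1-yloxy)methyl]benzene | C#CCOCc1ccc(OC)cc1 | intermediate
7 | (2Z)-3,7-dimethylocta-2,6-dien-1-yl acetate (neryl acetate) | CC(C)=CCC/C(C)=C\COC(C)=O | starting material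
8 | (2Z)-5-(3,3-dimethyloxiran-2-yl)-3-methylpent-2-en-1-yl acetate (racemic at the oxirane carbon) | CC1(C)OC1CC/C(C)=C\COC(C)=O | intermediate
9 | (2Z)-3-methyl-6-oxohex-2-en-1-yl acetate | O=CCC/C(C)=C\COC(C)=O | intermediate
10 | ethyl (2Z,6Z)-8-acetoxy-2,6-dimethylocta-2,6-dienoate | CCOC(=O)/C(C)=C\CC/C(C)=C\COC(C)=O | intermediate
11 | ethyl (2Z,6Z)-8-hydroxy-2,6-dimethylocta-2,6-dienoate | CCOC(=O)/C(C)=C\CC/C(C)=C\CO | intermediate
12 | ethyl (2Z,6Z)-2,6-dimethyl-8-oxoocta-2,6-dienoate | CCOC(=O)/C(C)=C\CC/C(C)=C\C=O | intermediate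
13 | methyl{3-[(4-methoxyphenyl)methoxy]prop-1-yn-1-yl}zinc (zinc acetylide of 6, not isolated) | C[Zn]C#CCOCc1ccc(OC)cc1 | intermediate
14 | ethyl (2Z,6Z,8S)-8-hydroxy-11-[(4-methoxyphenyl)methoxy]-2,6-dimethylundeca-2,6-dien-9-ynoate | CCOC(=O)/C(C)=C\CC/C(C)=C\[C@H](O)C#CCOCc1ccc(OC)cc1 | intermediate
15 | (2Z,6Z,8S)-11-[(4-methoxyphenyl)methoxy]-2,6-dimethylundeca-2,6-dien-9-yne-1,8-diol | OC/C(C)=C\CC/C(C)=C\[C@H](O)C#CCOCc1ccc(OC)cc1 | intermediate
16 | disodium salt of the five-membered alkenyl(alkoxy)alanate from 15 (Al on the alkene carbon bearing CH2OPMB and on the C8 oxygen; primary oxygen as alkoxide; not isolated) | [Na+].[Na+].[O-]C/C(C)=C\CC/C(C)=C\[C@@H]1O[Al-](OCCOC)(OCCOC)C(COCc2ccc(OC)cc2)=C1 | intermediate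
17 | (2Z,6Z,8S,9Z)-10-iodo-11-[(4-methoxyphenyl)methoxy]-2,6-dimethylundeca-2,6,9-triene-1,8-diol | OC/C(C)=C\CC/C(C)=C\[C@H](O)/C=C(\I)COCc1ccc(OC)cc1 | intermediate
18 | (5S)-5-[(1Z,5Z)-7-hydroxy-2,6-dimethylhepta-1,5-dien-1-yl]-3-{[(4-methoxyphenyl)methoxy]methyl}furan-2(5H)-one | OC/C(C)=C\CC/C(C)=C\[C@@H]1OC(=O)C(COCc2ccc(OC)cc2)=C1 | intermediate
19 | (2Z,6Z)-7-[(2S)-4-{[(4-methoxyphenyl)methoxy]methyl}-5-oxo-2,5-dihydrofuran-2-yl]-2,6-dimethylhepta-2,6-dienal | O=C/C(C)=C\CC/C(C)=C\[C@@H]1OC(=O)C(COCc2ccc(OC)cc2)=C1 | intermediate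
20 | (2Z,6Z)-7-[(2S)-4-{[(4-methoxyphenyl)methoxy]methyl}-5-oxo-2,5-dihydrofuran-2-yl]-2,6-dimethylhepta-2,6-dienoic acid | OC(=O)/C(C)=C\CC/C(C)=C\[C@@H]1OC(=O)C(COCc2ccc(OC)cc2)=C1 | intermediate
21 | (2Z,6Z)-7-[(2S)-4-{[(4-methoxyphenyl)methoxy]methyl}-5-oxo-2,5-dihydrofuran-2-yl]-2,6-dimethylhepta-2,6-dienoyl chloride (not isolated) | ClC(=O)/C(C)=C\CC/C(C)=C\[C@@H]1OC(=O)C(COCc2ccc(OC)cc2)=C1 | intermediate
22 | (5S)-5-[(1Z,5Z)-8-diazo-2,6-dimethyl-7-oxoocta-1,5-dien-1-yl]-3-{[(4-methoxyphenyl)methoxy]methyl}furan-2(5H)-one | [N-]=[N+]=CC(=O)/C(C)=C\CC/C(C)=C\[C@@H]1OC(=O)C(COCc2ccc(OC)cc2)=C1 | intermediate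
23 | (6S)-13-membered cyclic oxonium ylide: O-(4-methoxybenzyl)oxonium bridging C13 and the carbanionic C8, the butenolide C6 and C11 being joined by the chain C5–C4–C3–C2–C1–C10–C9–C8–O–C13 (not isolated) | O=C1O[C@H]2/C=C(/C)CC/C=C(/C)C(=O)[CH-][O+](Cc3ccc(OC)cc3)CC1=C2 | intermediate
24 | (6S,7S,8R)-8-[(4-methoxyphenyl)methoxy]-9-oxogermacra-1(10)Z,4Z,11(13)-trien-12,6-olide | C=C1C(=O)O[C@H]2/C=C(/C)CC/C=C(/C)C(=O)[C@H](OCc3ccc(OC)cc3)[C@@H]12 | intermediate
25 | (6S,7R,8R)-8-hydroxy-9-oxogermacra-1(10)Z,4Z,11(13)-trien-12,6-olide | C=C1C(=O)O[C@H]2/C=C(/C)CC/C=C(/C)C(=O)[C@H](O)[C@@H]12 | intermediate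
26 | (2S,3S)-2,3-dimethyloxirane-2-carboxylic 2,4,6-trichlorobenzoic anhydride (not isolated) | O=C(OC(=O)[C@@]1(C)O[C@H]1C)c1c(Cl)cc(Cl)cc1Cl | intermediate
27 | (6S,7S,8R)-8-{[(2S,3S)-2,3-dimethyloxiran-2-yl]carbonyloxy}-9-oxogermacra-1(10)Z,4Z,11(13)-trien-12,6-olide (CNP0183761.1) | C=C1C(=O)O[C@H]2/C=C(/C)CC/C=C(/C)C(=O)[C@H](OC(=O)[C@@]3(C)O[C@H]3C)[C@@H]12 | target

## Step count and risks

Total step count: 19. Longest linear sequence: 15 steps (steps 5–19, from neryl acetate 7 to 27).

Steps most likely to fail: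

Step 17 (Proposed new method). What may go wrong: the copper carbene is consumed by cyclopropanation of the nearby electron-rich C4=C5 bond or by insertion into an allylic C–H bond before the remote ether oxygen can close the 13-membered ylide; the ylide may also collapse by 1,2-shift of the p-methoxybenzyl group or bond to the wrong face of C7. Fallback, by known reactions and with the ring contraction done in two stages: it sets out from 22. DDQ (CH2Cl2/pH 7 buffer, 0 °C) removes the p-methoxybenzyl group to give the hydroxymethyl diazoketone (5S)-5-[(1Z,5Z)-8-diazo-2,6-dimethyl-7-oxoocta-1,5-dien-1-yl]-3-(hydroxymethyl)furan-2(5H)-one F1. Rh2(OAc)4-catalysed intramolecular O–H insertion at high dilution (CH2Cl2, rt), the fastest of the carbene reactions, then closes the 13-membered keto ether F2. Kinetic enolisation at C8 (LiHMDS, THF, −78 °C) triggers the enolate [2,3]-Wittig ring contraction, in the limit a Michael addition to C7 followed by β-elimination of the C13–O bond, and should give alcohol 25 directly. The route is rejoined at 25 and step 18 is not needed.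

Step 10. What may go wrong: Z to E isomerisation of the β,β-disubstituted enal at the Lewis-acidic zinc centres, or poor facial discrimination for a Z-enal. Fallback with reagent-controlled reduction in place of addition: it sets out from 12. Addition of the lithium acetylide of 6 (n-BuLi, THF, −78 °C; aldehyde over ester) gives the racemic propargylic alcohol ethyl (2Z,6Z)-8-hydroxy-11-[(4-methoxyphenyl)methoxy]-2,6-dimethylundeca-2,6-dien-9-ynoate F3. Oxidation with MnO2 (CH2Cl2, rt) gives the ynone ethyl (2Z,6Z)-11-[(4-methoxyphenyl)methoxy]-2,6-dimethyl-8-oxoundeca-2,6-dien-9-ynoate F4. CBS reduction ((S)-Me-CBS, catecholborane, toluene, −78 °C; alkyne as the small group) should set the (S)-carbinol, and the route is rejoined at 14.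

Step 13. What may go wrong: loss of configuration at the γ-carbon of the new 5-alkenylbutenolide through base-mediated deprotonation to the 2-oxidofuran, or palladium-induced ionisation of the allylic lactone C–O bond during the carbonylation. Fallback with carboxylation of an alkenyllithium and acid-mediated ring closure: it sets out from 17. Silylation of both hydroxyls (TBSCl, imidazole, DMF) gives the bis-silyl ether (2Z,6Z,8S,9Z)-1,8-bis[(tert-butyldimethylsilyl)oxy]-10-iodo-11-[(4-methoxyphenyl)methoxy]-2,6-dimethylundeca-2,6,9-triene F5. Iodine–lithium exchange (t-BuLi, Et2O, −78 °C) and trapping with methyl chloroformate gives the Z-enoate methyl (2Z,4S,5Z,9Z)-4,11-bis[(tert-butyldimethylsilyl)oxy]-2-{[(4-methoxyphenyl)methoxy]methyl}-6,10-dimethylundeca-2,5,9-trienoate F6. HF·pyridine (THF) removes both silyl groups, and the γ-hydroxy Z-enoate should lactonise under these base-free conditions. The route is rejoined at 18.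

## Further compounds

F1 | step 17 | (5S)-5-[(1Z,5Z)-8-diazo-2,6-dimethyl-7-oxoocta-1,5-dien-1-yl]-3-(hydroxymethyl)furan-2(5H)-one | [N-]=[N+]=CC(=O)/C(C)=C\CC/C(C)=C\[C@@H]1OC(=O)C(CO)=C1
F2 | step 17 | (6S)-13-membered keto ether in which the C13 oxygen is bonded to C8 (butenolide C6 and C11 joined by the chain C5–C4–C3–C2–C1–C10–C9–C8–O–C13) | O=C1O[C@H]2/C=C(/C)CC/C=C(/C)C(=O)COCC1=C2
F3 | step 10 | ethyl (2Z,6Z)-8-hydroxy-11-[(4-methoxyphenyl)methoxy]-2,6-dimethylundeca-2,6-dien-9-ynoate (racemic) | CCOC(=O)/C(C)=C\CC/C(C)=C\C(O)C#CCOCc1ccc(OC)cc1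
F4 | step 10 | ethyl (2Z,6Z)-11-[(4-methoxyphenyl)methoxy]-2,6-dimethyl-8-oxoundeca-2,6-dien-9-ynoate | CCOC(=O)/C(C)=C\CC/C(C)=C\C(=O)C#CCOCc1ccc(OC)cc1
F5 | step 13 | (2Z,6Z,8S,9Z)-1,8-bis[(tert-butyldimethylsilyl)oxy]-10-iodo-11-[(4-methoxyphenyl)methoxy]-2,6-dimethylundeca-2,6,9-triene | CC(C)(C)[Si](C)(C)OC/C(C)=C\CC/C(C)=C\[C@H](O[Si](C)(C)C(C)(C)C)/C=C(\I)COCc1ccc(OC)cc1
F6 | step 13 | methyl (2Z,4S,5Z,9Z)-4,11-bis[(tert-butyldimethylsilyl)oxy]-2-{[(4-methoxyphenyl)methoxy]methyl}-6,10-dimethylundeca-2,5,9-trienoate | COC(=O)/C(COCc1ccc(OC)cc1)=C\[C@@H](O[Si](C)(C)C(C)(C)C)/C=C(/C)CC/C=C(/C)CO[Si](C)(C)C(C)(C)C
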